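**Assumption:** Rubrolide A has no stereocentre, so "single enantiomer" adds nothing. The only stereochemical element is the exocyclic alkene, which is Z. The benzylidene aryl group is trans to C4 of the ring and cis to the ring oxygen.

## Retrosynthetic overview
1. Rubrolide A (**11**) comes from BBr3 demethylation of the bis(methyl ether) **9**, so both phenols stay masked as 2,6-dibromoanisoles until the last step.
2. **9** (4-aryl-5-(Z)-arylidene-butenolide) comes from a one-pot condensation of the symmetric ketone **7**, ArCH2COCH2Ar, with glyoxylic acid (**8**). This forms the C3–C4 bond, the butenolide ring (the only ring) and the Z-alkylidene in one operation. This is the new step.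
3. **7** comes from self-Claisen condensation of two molecules of methyl arylacetate **5**, then ester hydrolysis and decarboxylation.
4. **5** comes from 4-hydroxyphenylacetic acid (**1**) by dibromination and exhaustive methylation.

## Route

**Step 1**
Reactants: **1** 4-hydroxyphenylacetic acid; **2** bromine
Product: **3** 3,5-dibromo-4-hydroxyphenylacetic acid
Conditions: Br2 (2.1 equiv), AcOH, rt, 3 h
Reagents that add atoms: Br2, BrBr (two Br retained)
Why: Electrophilic aromatic bromination of a phenol. The para position is blocked, so both ortho positions are brominated.

**Step 2**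
Reactants: **3** 3,5-dibromo-4-hydroxyphenylacetic acid; **4** iodomethane
Product: **5** methyl 2-(3,5-dibromo-4-methoxyphenyl)acetate
Conditions: MeI (3.5 equiv), K2CO3 (3 equiv), DMF, rt, 12 h
Reagents that add atoms: MeI, CI (two CH3 retained, one on the ester and one on the ether)
Why: Williamson O-alkylation of the acidic dibromophenol and carboxylate O-alkylation, both in one operation.

**Step 3**
Reactants: **5** methyl 2-(3,5-dibromo-4-methoxyphenyl)acetate (first molecule, enolate donor); **5** methyl 2-(3,5-dibromo-4-methoxyphenyl)acetate (second molecule, acylating partner)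
Product: **6** methyl 2,4-bis(3,5-dibromo-4-methoxyphenyl)-3-oxobutanoate (MeOH is the only by-product)
Conditions: NaH (1.2 equiv), THF, 0 °C to reflux, 4 h; then aq. HCl workup
Reagents that add atoms: none (NaH is only a base)
Why: Claisen self-condensation of an arylacetate, 2 C10H10Br2O3 → C19H16Br4O5 + CH3OH. It is driven forward by deprotonation of the very acidic 2,4-diaryl-β-ketoester product, which is protonated on workup. The aryl bromides and aryl methyl ethers tolerate NaH.

**Step 4**
Reactants: **6** methyl 2,4-bis(3,5-dibromo-4-methoxyphenyl)-3-oxobutanoate
Product: **7** 1,3-bis(3,5-dibromo-4-methoxyphenyl)propan-2-one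
Conditions: AcOH / 6 M HCl (2:1), reflux, 12 h
Reagents that add atoms: none (the water used for hydrolysis ends up in MeOH and CO2, not in the product)
Why: Acid hydrolysis of the methyl ester, then decarboxylation of the β-keto acid through a cyclic six-membered transition state. The aryl methyl ethers and aryl bromides survive HCl/AcOH.

**Step 5**
Reactants: **7** 1,3-bis(3,5-dibromo-4-methoxyphenyl)propan-2-one; **8** glyoxylic acid monohydrate
Product: **9** (Z)-4-(3,5-dibromo-4-methoxyphenyl)-5-(3,5-dibromo-4-methoxybenzylidene)furan-2(5H)-one
Conditions: (i) **8** (1.2 equiv), TsOH·H2O (0.3 equiv), AcOH, 100 °C, 12 h; then, in the same pot, (ii) Ac2O (6 equiv), 100 °C, 3 h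
Reagents that add atoms: glyoxylic acid, O=CC(=O)O (supplies C2 and C3 of the butenolide; **7** + **8** → **9** + 2 H2O)
Why: Proposed new method: a desymmetrising one-pot aldol condensation, lactolisation and dehydrative alkylidene-lactone cascade that converts a symmetric 1,3-diarylacetone and glyoxylic acid directly into a 4-aryl-5-(Z)-arylidene-2(5H)-furanone. The mechanism has four stages.
- TsOH enolises one benzylic α-CH2 of **7**. The enol adds to the aldehyde of glyoxylic acid, and dehydration gives 3-aryl-4-oxo-5-arylpent-2-enoic acid, HO2C–CH=C(Ar)–C(=O)–CH2Ar.
- The alkene isomers interconvert by reversible conjugate addition under acid. The isomer with CO2H cis to the ketone is drained into the cyclic 5-hydroxy-5-benzyl-butenolide (pseudo-acid).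
- Ac2O acetylates the tertiary lactol hydroxyl. Loss of AcOH gives a ring-oxygen-stabilised 2-furanylium-type cation, and loss of the benzylic proton gives the exocyclic alkene.
- Elimination is under thermodynamic control in hot AcOH/TsOH. The Z-alkene has the arylidene aryl cis to the ring O and trans to the C4 aryl. The E-alkene would place the two aryl groups cis with A(1,3) strain, so the Z isomer is strongly preferred.
- Closest known reactions: acid-mediated condensation of deoxybenzoins or aryl methyl ketones with glyoxylic acid to 5-hydroxybutenolides or aroylacrylic acids, and Ac2O dehydration of 5-hydroxy-5-alkylbutenolides or enol-lactonisation of γ-keto acids to γ-alkylidenebutenolides. Applying this to a symmetric bis(benzyl) ketone to build the rubrolide core in one operation is the new element.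

**Step 6**
Reactants: **9** (Z)-4-(3,5-dibromo-4-methoxyphenyl)-5-(3,5-dibromo-4-methoxybenzylidene)furan-2(5H)-one; **10** boron tribromide
Product: **11** Rubrolide A
Conditions: BBr3 (1 M in CH2Cl2, 6 equiv), CH2Cl2, −78 °C to 0 °C, 3 h; quench with ice-water
Reagents that add atoms: none (BBr3, BrB(Br)Br, removes the methyl groups as MeBr; the phenol H comes from workup)
Why: Lewis-acid O-demethylation of aryl methyl ethers. BBr3 cleaves even these di-ortho-brominated anisoles. At low temperature the butenolide and the Z-alkene survive, and the aryl C–Br bonds are untouched. The Z geometry set in Step 5 is kept.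

## Compound list
1 | 4-hydroxyphenylacetic acid | OC(=O)Cc1ccc(O)cc1 | starting material
2 | bromine | BrBr | starting material (reagent)
3 | 3,5-dibromo-4-hydroxyphenylacetic acid | OC(=O)Cc1cc(Br)c(O)c(Br)c1 | intermediate
4 | iodomethane | CI | starting material (reagent)
5 | methyl 2-(3,5-dibromo-4-methoxyphenyl)acetate | COC(=O)Cc1cc(Br)c(OC)c(Br)c1 | intermediate
6 | methyl 2,4-bis(3,5-dibromo-4-methoxyphenyl)-3-oxobutanoate | COC(=O)C(c1cc(Br)c(OC)c(Br)c1)C(=O)Cc1cc(Br)c(OC)c(Br)c1 | intermediate
7 | 1,3-bis(3,5-dibromo-4-methoxyphenyl)propan-2-one | COc1c(Br)cc(CC(=O)Cc2cc(Br)c(OC)c(Br)c2)cc1Br | intermediate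
8 | glyoxylic acid (monohydrate) | O=CC(=O)O | starting material
9 | (Z)-4-(3,5-dibromo-4-methoxyphenyl)-5-(3,5-dibromo-4-methoxybenzylidene)furan-2(5H)-one | O=C1C=C(c2cc(Br)c(OC)c(Br)c2)/C(=C/c2cc(Br)c(OC)c(Br)c2)O1 | intermediate
10 | boron tribromide | BrB(Br)Br | starting material (reagent)
11 | Rubrolide A | O=C1C=C(c2cc(Br)c(O)c(Br)c2)/C(=C/c2cc(Br)c(O)c(Br)c2)O1 | target

## Totals
Total step count: 6. Longest linear sequence: 6 steps, from **1**.

## Three steps most likely to fail
1. **Step 5 (the proposed new step).** Risks are incomplete dehydration, an E-acid that will not cyclise, and competing double condensation.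
   - Fallback (known chemistry, different approach): build the rubrolide core from tetronic acid. Convert it to the 4-tosyloxyfuranone with TsCl/Et3N and couple with 4-methoxyphenylboronic acid (Suzuki).
   - Next, TBSOTf/iPr2NEt gives the 2-silyloxyfuran. A vinylogous Mukaiyama aldol with 3,5-dibromo-4-methoxybenzaldehyde, then dehydration, gives the Z-arylidene.
   - Finally, BBr3 demethylation and NBS (2.2 equiv) bromination of the one remaining unbrominated phenol ring give rubrolide A.
2. **Step 3 (self-Claisen).** Risks are poor conversion and side reactions of the aryl bromides.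
   - Fallback: ketene route. Hydrolyse **5** to the acid, convert it to the acid chloride, and treat with Et3N to dimerise the arylketene. Aqueous HCl/AcOH hydrolysis and decarboxylation of the dimer then give **7** without any enolate chemistry.
3. **Step 6 (BBr3 demethylation).** Risks are lactone opening, Z/E scrambling and bromine migration under the strong Lewis acid.
   - Fallback: move demethylation upstream. Treat ketone **7** with BBr3 to give the bisphenol, then run the Step 5 cascade on it. Ac2O acetylates the phenols, and the labile 2,6-dibromophenyl acetates are removed under mild conditions (NH2OH·HCl/NaOAc, MeOH, rt) to give **11**.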